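## The problem

Aspergimarin C (21) is a 3-substituted 5,8-dihydroxyisochroman-1-one. Ring A is the hydroquinone and ring B the δ-lactone; C3 carries a pentyl chain (C1'–C5') whose C4' oxygen is acylated by (R)-mevalonic acid (C1''–C5''). The three stereocenters are C3 (R), C4' (S) and the tertiary carbinol C3'' (R). They lie too far apart for one to control another, so each is best taken from the chiral pool and carried through untouched. The skeleton is simple, and the real questions are two: how the lactone carbonyl C1 is placed on C8a of a fully oxygenated arene, and in what order the five oxygens are unmasked. The free hydroquinone oxidises easily to the quinone, and the lactone and the secondary ester are base-labile. The mevalonate is a tertiary β-hydroxy ester that can dehydrate or undergo retro-aldol cleavage, and it collapses to (R)-mevalonolactone (16) once the ester is cleaved, so the end game has to be short and neutral. Two secondary oxygens, C3–O and C4'–O, must be told apart: one becomes the ring oxygen O2, the other the ester oxygen. The feature that makes the key step possible is that C8a–H is the only unsubstituted position ortho to the benzylic arm C4, because the other ortho position, C5, bears oxygen. The C3 hydroxyl of a 1-arylalkan-2-ol, which must end as O2, sits at the right distance to deliver palladium to exactly that C–H bond through a six-membered palladacycle.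

## Retrosynthesis

The two phenols and the primary hydroxyl of 21 are masked as benzyl ethers in 20. Cutting three O–benzyl bonds in the last step leaves only a neutral hydrogenolysis between the protected compound and the oxidation-prone hydroquinone. No C–O bond at a stereocenter is benzylic, so nothing else is at risk.

The ester bond C4'–O–C1'' of 20 is cut next, giving the lactone alcohol 15 and the acid 19. This is the most convergent cut, and it lets the valuable mevalonate enter after the uncertain metal-catalysed step. The forward reaction is a carbodiimide esterification of a secondary alcohol, in which the hindered tertiary hydroxyl of 19 should not compete.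

Acid 19 is traced to (R)-mevalonolactone (16), which already holds C3'' in the correct configuration. The lactone is opened to potassium mevalonate (17) and benzylated at the primary oxygen and the carboxylate to give 18. The benzyl ester is then saponified. Only the primary oxygen needs a permanent group, and the one chosen leaves in the final hydrogenolysis.

Alcohol 15 comes from its silyl ether 14. In 14 the bonds C8a–C1 and C1–O2 are cut together, which removes the carbonyl carbon as carbon monoxide (13) and leaves the 1-arylheptan-2-ol 12. The neighbouring cuts would be lactonisation of a preformed benzoate, or opening of an epoxide by an ortho-metalated benzamide, and both need an arene that already carries a carboxyl group between two substituents. Here the arene of 12 is a plain hydroquinone diether, which is simpler by one functional group and by the steps needed to install it. The forward reaction must palladate the single free ortho C–H bond without oxidising the secondary alcohol. The C6 oxygen of 12 is silylated so that only the C2 hydroxyl can direct.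

The chain of 12 is cut between C3 and C4 of the heptane (C1'–C2' of the target), giving the epoxide 6 and the bromide 10. Bromide 10 is used as its Grignard reagent 11. Each fragment carries one stereocenter and neither is touched in the coupling. The forward reaction is a copper-catalysed epoxide opening at the terminal carbon, which automatically leaves the C2 hydroxyl free and the C6 oxygen protected.

Epoxide 6 is cut at the aryl–CH2 bond (C4a–C4) to the aryl Grignard reagent 4, made from bromide 2, and (S)-epichlorohydrin (3), by way of the chlorohydrin 5. This takes C3 directly from a cheap chiral three-carbon unit. The alternative sequence of allylation, epoxidation and kinetic resolution would discard half of the material. Bromide 2 comes from 1,4-bis(benzyloxy)benzene (1), whose four ring positions are equivalent.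

Bromide 10 comes from (S)-butane-1,3-diol (7), which supplies C4'. The primary hydroxyl is tosylated (8), the secondary one silylated (9), and the tosylate is exchanged for bromide.

## Roads not taken

Alternative 1: The lactone C3–O2 bond would be made by inserting oxygen between C1 and C2 of an indanone. The forward key step uses a flavin Baeyer–Villiger monooxygenase with dioxygen and NADPH on the 2-substituted 4,7-dimethoxyindan-1-one A2, whose C2 epimerises under the reaction conditions. One enantiomer is oxidised with migration of the secondary carbon, giving the lactone A1 in a dynamic resolution. Its merits are real. C3 is set by the catalyst with no chiral three-carbon unit, A2 is a trivially assembled carbocycle, and no carbon monoxide or precious metal is needed. For the step that builds the lactone it is greener than the chosen plan and probably shorter. The weak points are specific to this target: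
- The electron-rich dimethoxyaryl group is intrinsically the better migrating group, so the enzyme has to override the normal regiochemistry on a substrate with a peri methoxy group and a long hydroxylated chain.
- The sense of enantioselection must happen to be R, and can be changed only by finding another enzyme.
- The methyl ethers of A1 cannot be removed after the mevalonate is attached. They must be cleaved first, which leaves two phenols competing with the C4' alcohol in the esterification or forces a reprotection.

Against the greener lactone formation the chosen plan sets a C3 configuration that is bought, not screened for, and benzyl ethers that survive to a single final hydrogenolysis.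

Alternative 2: Ring A would be built last by cutting C4a–C5 and C8–C8a. In the forward key step the diene 2,5-bis(trimethylsilyloxy)furan (A5) adds across the enoate double bond of the dihydropyranone A4, which already carries all three stereocenters and the mevalonate ester. Acid work-up opens the oxygen bridge and the enedione enolises to the hydroquinone A3. This is the most convergent of the four plans. The hydroquinone never needs protection, the symmetric diene removes any regiochemical question, and the facial selectivity of the cycloaddition is irrelevant because both new sp3 centers are aromatised. In these respects it is better than the chosen plan. Its weakness is reactivity. A5 is very moisture-sensitive and is known to combine with strongly activated dienophiles, whereas the β-unsubstituted δ-lactone enoate of A4 is a poor one. Forcing conditions would expose the tertiary β-hydroxy ester and invite eliminative opening of the lactone at the C3 oxygen. A3 still carries a benzyl ether, so the final hydrogenolysis is not saved. The chosen plan sets against the higher convergence a key step with direct precedent on the same substrate class, placed before the mevalonate is attached.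

Alternative 3: The cut is the C3–C1' bond together with C1–O2. In the forward key step SnCl4 converts the (4S)-4-alkoxypent-2-enylstannane A8 into an allyltin trichloride, which adds to the arylacetaldehyde A7 through a chair transition state with remote 1,5-induction from the C4' ether. The resulting Z-homoallylic alkoxide closes onto the ortho methyl ester to give the lactone A6. This road is better than the chosen plan in two respects: C1 is present from the start at the right oxidation level, so no C–H activation is needed, and the lactonisation is essentially assured. C3 is set by substrate control, with no chiral reagent. Its costs are these: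
- A7 is a 1,2,3,4-tetrasubstituted arene with an ester next to an enolisable acetaldehyde arm. It takes longer to make than bromide 2 and is prone to self-condensation and to closure to an isocoumarin under Lewis acid.
- The reagent is a stoichiometric organotin compound made in several steps.
- The 4-methoxybenzyl ether must survive SnCl4.
- The Z-alkene of A6 must afterwards be saturated without loss of the benzyl ethers, and the 4-methoxybenzyl group removed, before the route rejoins the esterification.

The chosen plan sets against the safer ring closure a shorter, tin-free sequence, with no redox adjustment of the side chain and both stereocenters taken intact from the chiral pool.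

Key step: step 8

Assumption: bromide 2 is prepared rather than purchased, and the amino acid ligand of the key step is taken to be N-(menthyloxycarbonyl)-L-leucine, a standard mono-N-protected amino acid for this reaction class.

## Steps

Step 1
Reactants: 1 1,4-bis(benzyloxy)benzene
Product: 2 2-bromo-1,4-bis(benzyloxy)benzene
Conditions: NBS (1.0 equiv), MeCN, rt, dark
Reagents that add atoms: N-bromosuccinimide, O=C1CCC(=O)N1Br
Why: Electrophilic aromatic bromination of an electron-rich hydroquinone diether; all four ring positions are equivalent and the first bromine deactivates the ring toward a second, so the monobromide should result.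

Step 2
Reactants: 2 2-bromo-1,4-bis(benzyloxy)benzene; 3 (S)-epichlorohydrin
Product: 5 (2S)-1-[2,5-bis(benzyloxy)phenyl]-3-chloropropan-2-ol, via aryl Grignard reagent 4 (not isolated)
Conditions: Mg, THF, 45 °C; then CuI (10 mol %), 3, THF, −40 → −10 °C; aq. NH4Cl
Reagents that add atoms: none
Why: Magnesium insertion gives the aryl Grignard reagent, and copper-catalysed epoxide opening at the unsubstituted ring carbon is faster at low temperature than displacement of chloride. The stereocenter of 3 is not touched and becomes the (S)-carbinol that will be C3.

Step 3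
Reactants: 5 (2S)-1-[2,5-bis(benzyloxy)phenyl]-3-chloropropan-2-ol
Product: 6 (2S)-2-{[2,5-bis(benzyloxy)phenyl]methyl}oxirane
Conditions: NaOH, THF/H2O, rt
Reagents that add atoms: none
Why: Intramolecular Williamson etherification (3-exo-tet) of the chlorohydrin alkoxide; the carbinol carbon carries the nucleophile and is not the electrophile, so its configuration is retained.

Step 4
Reactants: 7 (S)-butane-1,3-diol
Product: 8 (3S)-3-hydroxybutyl 4-methylbenzenesulfonate
Conditions: TsCl (1.05 equiv), Et3N, CH2Cl2, −20 → 0 °C
Reagents that add atoms: 4-methylbenzenesulfonyl chloride, Cc1ccc(cc1)S(=O)(=O)Cl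
Why: Selective sulfonylation of the primary over the secondary hydroxyl at low temperature, a standard differentiation of 1,3-diols; the stereocenter is not involved.

Step 5
Reactants: 8 (3S)-3-hydroxybutyl 4-methylbenzenesulfonate
Product: 9 (3S)-3-[(tert-butyldimethylsilyl)oxy]butyl 4-methylbenzenesulfonate
Conditions: TBSCl, imidazole, DMF, rt
Reagents that add atoms: tert-butyldimethylsilyl chloride, CC(C)(C)[Si](C)(C)Cl
Why: Standard imidazole-promoted silylation of a secondary alcohol; the C–O bond at the stereocenter is not broken.

Step 6
Reactants: 9 (3S)-3-[(tert-butyldimethylsilyl)oxy]butyl 4-methylbenzenesulfonate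
Product: 10 {[(2S)-4-bromobutan-2-yl]oxy}(tert-butyl)dimethylsilane
Conditions: LiBr, acetone, reflux
Reagents that add atoms: lithium bromide, [Li+].[Br-]
Why: SN2 displacement of a primary tosylate by bromide (Finkelstein-type exchange); the silyl ether and the remote stereocenter are unaffected.

Step 7
Reactants: 10 {[(2S)-4-bromobutan-2-yl]oxy}(tert-butyl)dimethylsilane; 6 (2S)-2-{[2,5-bis(benzyloxy)phenyl]methyl}oxirane
Product: 12 (2R,6S)-1-[2,5-bis(benzyloxy)phenyl]-6-[(tert-butyldimethylsilyl)oxy]heptan-2-ol, via alkyl Grignard reagent 11 (not isolated)
Conditions: Mg, THF, rt → 40 °C; then CuI (10 mol %), 6, THF, −30 → 0 °C; aq. NH4Cl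
Reagents that add atoms: none
Why: Copper-catalysed opening of a monosubstituted epoxide by a primary alkyl Grignard reagent at the terminal carbon. Both stereocenters are carried over from 6 and 10; the descriptor at the carbinol changes from S to R only because the CIP priorities of its neighbours change.

Step 8
Reactants: 12 (2R,6S)-1-[2,5-bis(benzyloxy)phenyl]-6-[(tert-butyldimethylsilyl)oxy]heptan-2-ol; 13 carbon monoxide
Product: 14 (3R)-5,8-bis(benzyloxy)-3-{(4S)-4-[(tert-butyldimethylsilyl)oxy]pentyl}isochroman-1-one
Conditions: Pd(OAc)2 (10 mol %), N-(menthyloxycarbonyl)-L-leucine (20 mol %), AgOAc (3 equiv), Li2CO3 (1 equiv), CO (1 atm), ClCH2CH2Cl, 110 °C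
Reagents that add atoms: none
Why: The C2 hydroxyl binds divalent palladium and, with the ligand carboxylate as internal base, concerted metalation–deprotonation at the only free ortho C–H bond (the future C8a) gives a six-membered oxapalladacycle. CO inserts into the aryl–palladium bond (C8a–C1), and C–O reductive elimination from the seven-membered acyl palladium alkoxide forms C1–O2, releasing zerovalent palladium that AgOAc reoxidises. The closest known reaction type is the Pd(OAc)2-catalysed, hydroxyl-directed ortho C–H carbonylation of phenethyl alcohols to isochroman-1-ones with mono-N-protected amino acid ligands, for which secondary alcohols are the less favourable class. Ring B closes by acyl C–O bond formation, formally a 6-exo-trig attack of the C3 alkoxide on the acyl carbon. No stereocenter is created; the C–O bond at the carbinol is not broken, so C3 stays R, and C4' is remote. Site selectivity is fixed by the substrate, since the other ortho position carries the C5 ether and the silyl ether at C4' cannot direct. The chemoselectivity needed is carbonylation over oxidation of the secondary alcohol to the ketone by β-hydride elimination; the ligand-accelerated C–H cleavage on an electron-rich ring and the CO atmosphere, which occupies the site needed for β-hydride elimination, are relied on for this. The benzyl and silyl ethers are inert to the buffered, non-nucleophilic medium.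

Step 9
Reactants: 14 (3R)-5,8-bis(benzyloxy)-3-{(4S)-4-[(tert-butyldimethylsilyl)oxy]pentyl}isochroman-1-one
Product: 15 (3R)-5,8-bis(benzyloxy)-3-[(4S)-4-hydroxypentyl]isochroman-1-one
Conditions: HF·pyridine, THF, 0 °C → rt
Reagents that add atoms: none
Why: Fluoride-mediated cleavage of a secondary silyl ether under non-basic conditions, so the lactone is neither opened nor transacylated; benzyl ethers are inert.

Step 10
Reactants: 16 (R)-mevalonolactone
Product: 18 benzyl (3R)-5-(benzyloxy)-3-hydroxy-3-methylpentanoate, via potassium (R)-mevalonate 17 (not isolated)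
Conditions: KOH (1.0 equiv), MeOH/H2O, rt; evaporate; NaH (1.1 equiv), BnBr (2.3 equiv), Bu4NI (cat.), DMF, 0 °C → rt
Reagents that add atoms: potassium hydroxide, [K+].[OH-]; benzyl bromide, BrCc1ccccc1
Why: Saponification opens the lactone to a carboxylate that cannot relactonise. Williamson benzylation of the less hindered primary alkoxide and SN2 benzylation of the carboxylate follow, and the tertiary hydroxyl stays free because only about one equivalent of hydride is used. The stereocenter is not involved.

Step 11
Reactants: 18 benzyl (3R)-5-(benzyloxy)-3-hydroxy-3-methylpentanoate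
Product: 19 (3R)-5-(benzyloxy)-3-hydroxy-3-methylpentanoic acid
Conditions: LiOH·H2O, THF/H2O, 0 °C → rt; then 1 M HCl to pH 3
Reagents that add atoms: lithium hydroxide, [Li+].[OH-]
Why: Ester saponification by acyl–oxygen cleavage; with the C5 oxygen benzylated the acid cannot close back to the lactone, and mild hydroxide at room temperature should not trigger retro-aldol cleavage of the carboxylate.

Step 12
Reactants: 15 (3R)-5,8-bis(benzyloxy)-3-[(4S)-4-hydroxypentyl]isochroman-1-one; 19 (3R)-5-(benzyloxy)-3-hydroxy-3-methylpentanoic acid
Product: 20 (2S)-5-[(3R)-5,8-bis(benzyloxy)-1-oxoisochroman-3-yl]pentan-2-yl (3R)-5-(benzyloxy)-3-hydroxy-3-methylpentanoate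
Conditions: DCC, DMAP, CH2Cl2, 0 °C → rt
Reagents that add atoms: none
Why: Steglich esterification; the acyl group is transferred to the only free hydroxyl of 15 with retention at C4', because the alcohol C–O bond is not broken. The tertiary hydroxyl of 19 is too hindered to be acylated at a competitive rate.

Step 13
Reactants: 20 (2S)-5-[(3R)-5,8-bis(benzyloxy)-1-oxoisochroman-3-yl]pentan-2-yl (3R)-5-(benzyloxy)-3-hydroxy-3-methylpentanoate
Product: 21 aspergimarin C, (2S)-5-[(3R)-5,8-dihydroxy-1-oxoisochroman-3-yl]pentan-2-yl (3R)-3,5-dihydroxy-3-methylpentanoate
Conditions: H2 (1 atm), 10% Pd/C, EtOAc, rt; work-up under argon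
Reagents that add atoms: none
Why: Catalytic hydrogenolysis of two aryl benzyl ethers and one alkyl benzyl ether under neutral conditions. The lactone, the ester and the tertiary alcohol are inert, and no C–O bond at a stereocenter is benzylic.

## Compound list

1 | 1,4-bis(benzyloxy)benzene | c1ccc(COc2ccc(OCc3ccccc3)cc2)cc1 | starting material
2 | 2-bromo-1,4-bis(benzyloxy)benzene | Brc1cc(OCc2ccccc2)ccc1OCc1ccccc1 | intermediate
3 | (S)-epichlorohydrin | ClC[C@@H]1CO1 | starting material
4 | [2,5-bis(benzyloxy)phenyl]magnesium bromide | Br[Mg]c1cc(OCc2ccccc2)ccc1OCc1ccccc1 | intermediate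
5 | (2S)-1-[2,5-bis(benzyloxy)phenyl]-3-chloropropan-2-ol | ClC[C@@H](O)Cc1cc(OCc2ccccc2)ccc1OCc1ccccc1 | intermediate
6 | (2S)-2-{[2,5-bis(benzyloxy)phenyl]methyl}oxirane | C(c1cc(OCc2ccccc2)ccc1OCc1ccccc1)[C@H]1CO1 | intermediate
7 | (S)-butane-1,3-diol | C[C@H](O)CCO | starting material
8 | (3S)-3-hydroxybutyl 4-methylbenzenesulfonate | C[C@H](O)CCOS(=O)(=O)c1ccc(C)cc1 | intermediate
9 | (3S)-3-[(tert-butyldimethylsilyl)oxy]butyl 4-methylbenzenesulfonate | C[C@H](O[Si](C)(C)C(C)(C)C)CCOS(=O)(=O)c1ccc(C)cc1 | intermediate
10 | {[(2S)-4-bromobutan-2-yl]oxy}(tert-butyl)dimethylsilane | C[C@H](O[Si](C)(C)C(C)(C)C)CCBr | intermediate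
11 | {(3S)-3-[(tert-butyldimethylsilyl)oxy]butyl}magnesium bromide | C[C@H](O[Si](C)(C)C(C)(C)C)CC[Mg]Br | intermediate
12 | (2R,6S)-1-[2,5-bis(benzyloxy)phenyl]-6-[(tert-butyldimethylsilyl)oxy]heptan-2-ol | C[C@@H](CCC[C@@H](O)Cc1cc(OCc2ccccc2)ccc1OCc1ccccc1)O[Si](C)(C)C(C)(C)C | intermediate
13 | carbon monoxide | [C-]#[O+] | starting material
14 | (3R)-5,8-bis(benzyloxy)-3-{(4S)-4-[(tert-butyldimethylsilyl)oxy]pentyl}isochroman-1-one | C[C@@H](CCC[C@@H]1Cc2c(OCc3ccccc3)ccc(OCc3ccccc3)c2C(=O)O1)O[Si](C)(C)C(C)(C)C | intermediate
15 | (3R)-5,8-bis(benzyloxy)-3-[(4S)-4-hydroxypentyl]isochroman-1-one | C[C@@H](CCC[C@@H]1Cc2c(OCc3ccccc3)ccc(OCc3ccccc3)c2C(=O)O1)O | intermediate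
16 | (R)-mevalonolactone | C[C@@]1(O)CCOC(=O)C1 | starting material
17 | potassium (3R)-3,5-dihydroxy-3-methylpentanoate (potassium (R)-mevalonate) | C[C@@](O)(CCO)CC(=O)[O-].[K+] | intermediate
18 | benzyl (3R)-5-(benzyloxy)-3-hydroxy-3-methylpentanoate | C[C@@](O)(CCOCc1ccccc1)CC(=O)OCc1ccccc1 | intermediate
19 | (3R)-5-(benzyloxy)-3-hydroxy-3-methylpentanoic acid | C[C@@](O)(CCOCc1ccccc1)CC(=O)O | intermediate
20 | (2S)-5-[(3R)-5,8-bis(benzyloxy)-1-oxoisochroman-3-yl]pentan-2-yl (3R)-5-(benzyloxy)-3-hydroxy-3-methylpentanoate | C[C@@H](CCC[C@@H]1Cc2c(OCc3ccccc3)ccc(OCc3ccccc3)c2C(=O)O1)OC(=O)C[C@](C)(O)CCOCc1ccccc1 | intermediate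
21 | aspergimarin C | C[C@@H](CCC[C@@H]1Cc2c(O)ccc(O)c2C(=O)O1)OC(=O)C[C@](C)(O)CCO | target

## Step count and risks

Total: 13 steps. Longest linear sequence: 8 steps (1 → 2 → 5 → 6 → 12 → 14 → 15 → 20 → 21; the branch from 7 is equally long). The mevalonate branch from 16 contributes two steps before the convergence.

Step 8 (key step). The most likely failure is slow palladation at a C–H bond that lies between the arm-bearing C4a and the C8 ether. A secondary alcohol has less conformational assistance than a tertiary one, so oxidation of the alcohol to the ketone by β-hydride elimination could overtake carbonylation. The fallback forms the same C8a–C1 bond by electrophilic substitution and adjusts the oxidation level afterwards. It sets out from 12. Methoxymethylation (MOMCl, iPr2NEt, CH2Cl2) would give the acetal 1,4-bis(benzyloxy)-2-[(2R,6S)-6-[(tert-butyldimethylsilyl)oxy]-2-(methoxymethoxy)heptyl]benzene F1. TMSOTf in CH2Cl2 at low temperature would then ionise F1 to an oxocarbenium ion that closes onto the only free ortho position, activated by the ortho ether at C8. This oxa-Pictet–Spengler-type cyclisation would give (3R)-5,8-bis(benzyloxy)-3-{(4S)-4-[(tert-butyldimethylsilyl)oxy]pentyl}isochroman F2. Hydride abstraction at C1 with DDQ in wet CH2Cl2 would give the lactol (3R)-5,8-bis(benzyloxy)-3-{(4S)-4-[(tert-butyldimethylsilyl)oxy]pentyl}isochroman-1-ol F3, and oxidation with TEMPO and PhI(OAc)2 would return to the route at 14.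

Step 10. Two things may go wrong. Benzylation may spill over to the tertiary alkoxide, or, once the ester has formed, a tertiary alkoxide may undergo retro-aldol fragmentation. Carboxylate alkylation ahead of ether formation would also lead back to the lactone. The fallback changes the protecting group on the primary oxygen and sets out from 17. TBSCl and imidazole in DMF would give tert-butyldimethylsilyl (3R)-5-[(tert-butyldimethylsilyl)oxy]-3-hydroxy-3-methylpentanoate F4, and K2CO3 in aqueous MeOH would cleave the silyl ester to (3R)-5-[(tert-butyldimethylsilyl)oxy]-3-hydroxy-3-methylpentanoic acid F5. Steglich esterification with 15 would give (2S)-5-[(3R)-5,8-bis(benzyloxy)-1-oxoisochroman-3-yl]pentan-2-yl (3R)-5-[(tert-butyldimethylsilyl)oxy]-3-hydroxy-3-methylpentanoate F6. HF·pyridine would then free the primary alcohol to give (2S)-5-[(3R)-5,8-bis(benzyloxy)-1-oxoisochroman-3-yl]pentan-2-yl (3R)-3,5-dihydroxy-3-methylpentanoate F7, and hydrogenolysis over Pd/C would return to the route at 21, at the cost of one extra step.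

Step 12. Acylation of the hindered secondary alcohol may be slow. The activated β-hydroxy acid could then dehydrate to the enoate or rearrange to the N-acylurea. The fallback masks the tertiary hydroxyl and sets out from 18. TESOTf and 2,6-lutidine would give benzyl (3R)-5-(benzyloxy)-3-methyl-3-[(triethylsilyl)oxy]pentanoate F8, and LiOH would give (3R)-5-(benzyloxy)-3-methyl-3-[(triethylsilyl)oxy]pentanoic acid F9. Yamaguchi esterification with 15 (2,4,6-trichlorobenzoyl chloride, Et3N, then DMAP) would give (2S)-5-[(3R)-5,8-bis(benzyloxy)-1-oxoisochroman-3-yl]pentan-2-yl (3R)-5-(benzyloxy)-3-methyl-3-[(triethylsilyl)oxy]pentanoate F10. HF·pyridine would return to the route at 20.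

Step 7. The epoxide 6 may be opened by bromide from the magnesium halide present, or may rearrange under Lewis acid before the cuprate attacks. Wurtz coupling may also erode the formation of 11. The fallback reverses the order in which the three-carbon unit is joined and sets out from 11 and from 2. Copper-catalysed opening of (R)-epichlorohydrin by 11 would give (2R,6S)-6-[(tert-butyldimethylsilyl)oxy]-1-chloroheptan-2-ol F11, and NaOH would close it to tert-butyldimethyl{[(2S)-5-[(2R)-oxiran-2-yl]pentan-2-yl]oxy}silane F12. F12 is a plain alkyl oxirane with no benzylic position. Opening it at the terminal carbon with the aryl Grignard reagent 4 and CuI would return to the route at 12 with the same configuration.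

## Further compounds

F1 | step 8 | 1,4-bis(benzyloxy)-2-[(2R,6S)-6-[(tert-butyldimethylsilyl)oxy]-2-(methoxymethoxy)heptyl]benzene | C[C@@H](CCC[C@@H](OCOC)Cc1cc(OCc2ccccc2)ccc1OCc1ccccc1)O[Si](C)(C)C(C)(C)C
F2 | step 8 | (3R)-5,8-bis(benzyloxy)-3-{(4S)-4-[(tert-butyldimethylsilyl)oxy]pentyl}isochroman | C[C@@H](CCC[C@@H]1Cc2c(OCc3ccccc3)ccc(OCc3ccccc3)c2CO1)O[Si](C)(C)C(C)(C)C
F3 | step 8 | (3R)-5,8-bis(benzyloxy)-3-{(4S)-4-[(tert-butyldimethylsilyl)oxy]pentyl}isochroman-1-ol (either C1 epimer) | C[C@@H](CCC[C@@H]1Cc2c(OCc3ccccc3)ccc(OCc3ccccc3)c2C(O)O1)O[Si](C)(C)C(C)(C)C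
F4 | step 10 | tert-butyldimethylsilyl (3R)-5-[(tert-butyldimethylsilyl)oxy]-3-hydroxy-3-methylpentanoate | C[C@@](O)(CCO[Si](C)(C)C(C)(C)C)CC(=O)O[Si](C)(C)C(C)(C)C
F5 | step 10 | (3R)-5-[(tert-butyldimethylsilyl)oxy]-3-hydroxy-3-methylpentanoic acid | C[C@@](O)(CCO[Si](C)(C)C(C)(C)C)CC(=O)O
F6 | step 10 | (2S)-5-[(3R)-5,8-bis(benzyloxy)-1-oxoisochroman-3-yl]pentan-2-yl (3R)-5-[(tert-butyldimethylsilyl)oxy]-3-hydroxy-3-methylpentanoate | C[C@@H](CCC[C@@H]1Cc2c(OCc3ccccc3)ccc(OCc3ccccc3)c2C(=O)O1)OC(=O)C[C@](C)(O)CCO[Si](C)(C)C(C)(C)C
F7 | step 10 | (2S)-5-[(3R)-5,8-bis(benzyloxy)-1-oxoisochroman-3-yl]pentan-2-yl (3R)-3,5-dihydroxy-3-methylpentanoate | C[C@@H](CCC[C@@H]1Cc2c(OCc3ccccc3)ccc(OCc3ccccc3)c2C(=O)O1)OC(=O)C[C@](C)(O)CCO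
F8 | step 12 | benzyl (3R)-5-(benzyloxy)-3-methyl-3-[(triethylsilyl)oxy]pentanoate | C[C@@](O[Si](CC)(CC)CC)(CCOCc1ccccc1)CC(=O)OCc1ccccc1
F9 | step 12 | (3R)-5-(benzyloxy)-3-methyl-3-[(triethylsilyl)oxy]pentanoic acid | C[C@@](O[Si](CC)(CC)CC)(CCOCc1ccccc1)CC(=O)O
F10 | step 12 | (2S)-5-[(3R)-5,8-bis(benzyloxy)-1-oxoisochroman-3-yl]pentan-2-yl (3R)-5-(benzyloxy)-3-methyl-3-[(triethylsilyl)oxy]pentanoate | C[C@@H](CCC[C@@H]1Cc2c(OCc3ccccc3)ccc(OCc3ccccc3)c2C(=O)O1)OC(=O)C[C@](C)(O[Si](CC)(CC)CC)CCOCc1ccccc1
F11 | step 7 | (2R,6S)-6-[(tert-butyldimethylsilyl)oxy]-1-chloroheptan-2-ol | ClC[C@H](O)CCC[C@H](C)O[Si](C)(C)C(C)(C)C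
F12 | step 7 | tert-butyldimethyl{[(2S)-5-[(2R)-oxiran-2-yl]pentan-2-yl]oxy}silane | C1[C@H](O1)CCC[C@H](C)O[Si](C)(C)C(C)(C)C
A1 | alternative 1 | (3R)-3-[(4S)-4-hydroxypentyl]-5,8-dimethoxyisochroman-1-one | C[C@@H](CCC[C@@H]1Cc2c(OC)ccc(OC)c2C(=O)O1)O
A2 | alternative 1 | 2-[(4S)-4-hydroxypentyl]-4,7-dimethoxyindan-1-one (C2 epimers in equilibrium) | C[C@H](O)CCCC1Cc2c(OC)ccc(OC)c2C1=O
A3 | alternative 2 | aspergimarin C primary benzyl ether, (2S)-5-[(3R)-5,8-dihydroxy-1-oxoisochroman-3-yl]pentan-2-yl (3R)-5-(benzyloxy)-3-hydroxy-3-methylpentanoate | C[C@@H](CCC[C@@H]1Cc2c(O)ccc(O)c2C(=O)O1)OC(=O)C[C@](C)(O)CCOCc1ccccc1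
A4 | alternative 2 | (2S)-5-[(2R)-6-oxo-3,6-dihydro-2H-pyran-2-yl]pentan-2-yl (3R)-5-(benzyloxy)-3-hydroxy-3-methylpentanoate | C[C@@H](CCC[C@@H]1CC=CC(=O)O1)OC(=O)C[C@](C)(O)CCOCc1ccccc1
A5 | alternative 2 | 2,5-bis(trimethylsilyloxy)furan | C[Si](C)(C)Oc1ccc(O[Si](C)(C)C)o1
A6 | alternative 3 | (3R)-5,8-bis(benzyloxy)-3-[(2Z,4S)-4-(4-methoxybenzyloxy)pent-2-en-1-yl]isochroman-1-one | C[C@@H](/C=C\C[C@@H]1Cc2c(OCc3ccccc3)ccc(OCc3ccccc3)c2C(=O)O1)OCc1ccc(OC)cc1
A7 | alternative 3 | methyl 3,6-bis(benzyloxy)-2-(2-oxoethyl)benzoate | COC(=O)c1c(CC=O)c(OCc2ccccc2)ccc1OCc1ccccc1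
A8 | alternative 3 | tributyl[(2E,4S)-4-(4-methoxybenzyloxy)pent-2-en-1-yl]stannane | CCCC[Sn](CCCC)(CCCC)C/C=C/[C@H](C)OCc1ccc(OC)cc1
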